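**Retrosynthetic overview**
- Rubrolide A is unmasked last by twofold O-demethylation of its bis(methyl ether).
- The butenolide is cut at C3=C4, not at the exocyclic alkene. The (Z)-enol of a 1,3-diaryl-1,2-diketone (an α-hydroxychalcone) is O-acylated by Ph3P=C=C=O and then undergoes an intramolecular Wittig reaction.
- In that [2+2] event the γ-lactone ring and a fused 1,2-oxaphosphetane ring close together; loss of Ph3P=O leaves the butenolide, and the (Z)-benzylidene is inherited from the (Z)-enol.
- The α-hydroxychalcone comes from base isomerisation of a trans-epoxy ketone, made in one pot (Claisen–Schmidt, then Weitz–Scheffer) from two brominated anisole building blocks.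
- Ring order: arenes bought; oxirane (temporary); lactone plus oxaphosphetane in one event; the four-membered ring collapses and the butenolide stays.

Assumption: the target has no stereocentre, so "single enantiomer" is read as the single (Z)-alkene isomer drawn; both methyl ether building blocks are taken as catalogue compounds (each is otherwise one O-methylation from the cheap bromophenol).

**Step 1**
Reactants: 1 3,5-dibromo-4-methoxybenzaldehyde; 2 1-(3,5-dibromo-4-methoxyphenyl)ethan-1-one
Product: 4 rac-[(2R,3S)-3-(3,5-dibromo-4-methoxyphenyl)oxiran-2-yl](3,5-dibromo-4-methoxyphenyl)methanone (trans-epoxy ketone), via chalcone 3 (not isolated)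
Conditions: NaOH (0.3 equiv, 2 M aq), THF/MeOH 1:1, 0 °C to rt, 6 h; then 30% aq H2O2 (3 equiv), 0 °C to rt, 3 h
Reagents that add atoms: hydrogen peroxide, OO
Why: Claisen–Schmidt aldol condensation gives the (E)-chalcone, and the same alkaline medium then epoxidises the electron-poor enone by hydroperoxide conjugate addition and ring closure (Weitz–Scheffer epoxidation), giving the trans epoxide as a racemate whose two stereocentres are erased in step 2; aryl bromides and methyl ethers are inert to cold dilute alkaline peroxide.

**Step 2**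
Reactants: 4 trans-epoxy ketone
Product: 5 (Z)-1,3-bis(3,5-dibromo-4-methoxyphenyl)-2-hydroxyprop-2-en-1-one (Z-enol of the 1,2-diketone)
Conditions: NaOH (1.2 equiv, 1 M aq), EtOH/THF 2:1, degassed, Ar, 60 °C, 20 min; then 1 M HCl, 0 °C
Reagents that add atoms: none
Why: Base-mediated isomerisation of an α,β-epoxy ketone to a diosphenol, in which hydroxide opens the oxirane and E1cB loss of the benzylic oxygen from the enolate gives the 1,2-diketone, which rests as its enolate and is protonated to the conjugated, hydrogen-bonded enol; the (Z)-geometry (aryl cis to OH, trans to the aroyl group) is the thermodynamic one and equilibrates through the diketone tautomer, and short time without oxygen avoids benzilic acid rearrangement and oxidative cleavage.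

**Step 3**
Reactants: 5 (Z)-enol of the 1,2-diketone; 6 (triphenylphosphoranylidene)ketene (Ph3P=C=C=O)
Product: 9 (Z)-4-(3,5-dibromo-4-methoxyphenyl)-5-[(3,5-dibromo-4-methoxyphenyl)methylidene]furan-2(5H)-one (di-O-methylrubrolide A), via ester ylide 7 (not isolated), via bicyclic oxaphosphetane 8 (not isolated)
Conditions: Ph3P=C=C=O (1.3 equiv), toluene, Ar, 60 °C, 1 h, then reflux (110 °C), 12 h
Reagents that add atoms: (triphenylphosphoranylidene)ketene 6, O=C=C=P(c1ccccc1)(c1ccccc1)c1ccccc1
Why: Proposed new method: the acidic enol O–H adds across the ketene C=C of Ph3P=C=C=O to give the (Z)-enol ester ylide 7, whose ylide carbon then adds 5-exo to the adjacent aryl ketone in an intramolecular Wittig [2+2] that closes the γ-lactone ring and the 1,2-oxaphosphetane ring in the same bond-forming event (cis-fused bicycle 8), and cycloreversion with loss of Ph3P=O leaves the C3=C4 double bond, while the competing conjugate addition would be a disfavoured 5-endo closure; the exocyclic (Z)-alkene is carried over untouched from the enol and is also the more stable isomer; the closest known reaction types are the domino addition/intramolecular Wittig olefination of Ph3P=C=C=O with α-hydroxy ketones (butenolides) and with ortho-hydroxyaryl ketones (coumarins).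

**Step 4**
Reactants: 9 di-O-methylrubrolide A
Product: 10 Rubrolide A
Conditions: BBr3 (6 equiv), CH2Cl2, −78 °C to rt, 16 h; then ice-water
Reagents that add atoms: none
Why: Lewis acid ether cleavage (BBr3 demethylation), in which boron binds the twisted di-ortho-brominated methoxy oxygens and bromide removes each methyl by SN2, the aryl borates hydrolysing on quench; the lactone, the enol-ester alkene and the aryl bromides are inert at or below room temperature, so the (Z)-geometry is untouched.

**Compound list**
1 | 3,5-dibromo-4-methoxybenzaldehyde | O=Cc1cc(Br)c(OC)c(Br)c1 | starting material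
2 | 1-(3,5-dibromo-4-methoxyphenyl)ethan-1-one | CC(=O)c1cc(Br)c(OC)c(Br)c1 | starting material
3 | (E)-1,3-bis(3,5-dibromo-4-methoxyphenyl)prop-2-en-1-one (chalcone) | O=C(/C=C/c1cc(Br)c(OC)c(Br)c1)c1cc(Br)c(OC)c(Br)c1 | intermediate
4 | rac-[(2R,3S)-3-(3,5-dibromo-4-methoxyphenyl)oxiran-2-yl](3,5-dibromo-4-methoxyphenyl)methanone (trans; one enantiomer drawn) | O=C(c1cc(Br)c(OC)c(Br)c1)[C@@H]1O[C@H]1c1cc(Br)c(OC)c(Br)c1 | intermediate
5 | (Z)-1,3-bis(3,5-dibromo-4-methoxyphenyl)-2-hydroxyprop-2-en-1-one (enol of the 1,2-diketone; aryl cis to OH) | O=C(c1cc(Br)c(OC)c(Br)c1)/C(O)=C/c1cc(Br)c(OC)c(Br)c1 | intermediate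
6 | (triphenylphosphoranylidene)ketene, Ph3P=C=C=O | O=C=C=P(c1ccccc1)(c1ccccc1)c1ccccc1 | starting material
7 | (Z)-1,3-bis(3,5-dibromo-4-methoxyphenyl)-3-oxoprop-1-en-2-yl (triphenyl-λ5-phosphanylidene)acetate (ester ylide) | O=C(c1cc(Br)c(OC)c(Br)c1)/C(OC(=O)C=P(c1ccccc1)(c1ccccc1)c1ccccc1)=C/c1cc(Br)c(OC)c(Br)c1 | intermediate
8 | rac-cis-(4Z)-5-(3,5-dibromo-4-methoxyphenyl)-4-[(3,5-dibromo-4-methoxyphenyl)methylidene]-7,7,7-triphenyl-3,6-dioxa-7λ5-phosphabicyclo[3.2.0]heptan-2-one (lactone-fused 1,2-oxaphosphetane; one enantiomer drawn) | O=C1O/C(=C\c2cc(Br)c(OC)c(Br)c2)[C@]2(c3cc(Br)c(OC)c(Br)c3)OP(c3ccccc3)(c3ccccc3)(c3ccccc3)[C@H]12 | intermediate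
9 | (Z)-4-(3,5-dibromo-4-methoxyphenyl)-5-[(3,5-dibromo-4-methoxyphenyl)methylidene]furan-2(5H)-one (di-O-methylrubrolide A) | O=C1C=C(c2cc(Br)c(OC)c(Br)c2)/C(=C/c2cc(Br)c(OC)c(Br)c2)O1 | intermediate
10 | Rubrolide A, (Z)-4-(3,5-dibromo-4-hydroxyphenyl)-5-[(3,5-dibromo-4-hydroxyphenyl)methylidene]furan-2(5H)-one | O=C1C=C(c2cc(Br)c(O)c(Br)c2)/C(=C/c2cc(Br)c(O)c(Br)c2)O1 | target

**Totals**
Total step count: 4. Longest linear sequence: 4 steps (1 and 2 to 4 to 5 to 9 to 10).

**Steps most likely to fail, with fallbacks**

Step 3 is the most exposed. The enolate of 5 is ambident, so C-acylation can compete, and the stabilised ylide may olefinate the cross-conjugated aryl ketone only slowly. The fallback sets out from 5. The enol oxygen is acylated with (diethoxyphosphoryl)acetic acid (DCC, DMAP cat., CH2Cl2, 0 °C) to give (Z)-1,3-bis(3,5-dibromo-4-methoxyphenyl)-3-oxoprop-1-en-2-yl (diethoxyphosphoryl)acetate F1. The ring is then closed with the more nucleophilic phosphonate carbanion in an intramolecular Horner–Wadsworth–Emmons olefination (LiCl, DBU, MeCN, rt). This comes back to the route at 9.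

Step 2 is second. Hydroxide can push the diketone on to the benzilic acid rearrangement product or cleave the diol intermediate by retro-aldol reaction. The fallback sets out from 4 and avoids base. The oxirane is opened at the benzylic carbon with HBr (48% aq, CHCl3, 0 °C) to give rac-(2S,3R)-3-bromo-1,3-bis(3,5-dibromo-4-methoxyphenyl)-2-hydroxypropan-1-one F2 (mainly the anti-opened diastereomer; its stereocentres are erased later). The secondary alcohol is oxidised with Dess–Martin periodinane (CH2Cl2, rt) to racemic 3-bromo-1,3-bis(3,5-dibromo-4-methoxyphenyl)propane-1,2-dione F3. Reductive removal of the activated bromine (NaI, Na2S2O3, AcOH/THF, rt) gives the enol directly. This comes back to the route at 5.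

Step 1 is third. The tetrabrominated chalcone 3 may precipitate and epoxidise incompletely in the one-pot protocol. The fallback sets out from 2. α-Bromination (CuBr2, EtOAc/CHCl3, reflux) gives 2-bromo-1-(3,5-dibromo-4-methoxyphenyl)ethan-1-one F4. A Darzens condensation with 1 (K2CO3, MeOH/THF, 0 °C to rt) forms the C–C bond and the oxirane together without passing through the chalcone. This comes back to the route at 4.

**Further compounds**
F1 | step 3 | (Z)-1,3-bis(3,5-dibromo-4-methoxyphenyl)-3-oxoprop-1-en-2-yl (diethoxyphosphoryl)acetate | O=C(c1cc(Br)c(OC)c(Br)c1)/C(OC(=O)CP(=O)(OCC)OCC)=C/c1cc(Br)c(OC)c(Br)c1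
F2 | step 2 | rac-(2S,3R)-3-bromo-1,3-bis(3,5-dibromo-4-methoxyphenyl)-2-hydroxypropan-1-one | O=C(c1cc(Br)c(OC)c(Br)c1)[C@H](O)[C@H](Br)c1cc(Br)c(OC)c(Br)c1
F3 | step 2 | racemic 3-bromo-1,3-bis(3,5-dibromo-4-methoxyphenyl)propane-1,2-dione | O=C(c1cc(Br)c(OC)c(Br)c1)C(=O)C(Br)c1cc(Br)c(OC)c(Br)c1
F4 | step 1 | 2-bromo-1-(3,5-dibromo-4-methoxyphenyl)ethan-1-one | O=C(CBr)c1cc(Br)c(OC)c(Br)c1
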